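Follow the excess, not the yield.

common to all: left-handed substrate 0.050 M; right-handed substrate 0.050 M

| charge | reagent | remark | time |
|---|---|---|---|
| Thursday's | 0.30 M | run made earlier |  |
| flask | 0.200 M |  | 50 h |

Thursday's run (percent of the left-handed substrate and right-handed substrate together charged)

| time / h | left-handed product / % | right-handed product / % | left-handed substrate / % |
|---|---|---|---|
| 2.00 | 11 | 8 | 32 |
| 5.00 | 28 | 8 | 21 |
| 10.0 | 35 | 24 | 19 |
| 15.0 | 36 | 29 | 10 |

(readings scatter by 2 percentage points)

1. excess of left-handed product over right-handed product in the product at 2.5 h
2. excess of left-handed product over right-handed product in the product at 50 h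
3. part of the left-handed substrate and right-handed substrate charged together that has reacted at 50 h

- reagent is single-handed; left-handed substrate and right-handed substrate are mirror images of each other, charged as a racemate, each of them at the stated concentration
- what has gone into achiral form counts as reacted
- an excess is below zero if the other one leads
- the handed part of reagent does not stay in what it makes, so the products of the two hands are mirror images too

In Thursday's run the excess of left-handed product over right-handed product reads 55.6% at 5.00 h and 10.8% at 15.0 h. The reading at 2.00 h is set aside, since it rests on a difference of 3 percentage points against a scatter of 2 points per reading. The two kept readings give 4.22 h, a rough reading of τ, the excess half-life: the time in which the excess in the product halves.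

The products are mirror images, so a balance between them stands at zero excess: kinetic control gives way to thermodynamic control. Thursday's run stopped after 3.55 half-lives. The new flask, with 0.200 M of reagent against 0.30 M, runs 11.8, and τ is taken as the same in both. Because τ is short against 50 h, Thursday's 10.8%, carried on at that τ from 15.0 h, shrinks to 0.0344%. My reckoning therefore makes the excess at 50 h small and, with the excess falling, puts the excess at 2.5 h at 55.6% or above, since 2.5 h comes before that reading at 5.00 h.

The forecast gives 35%, 9% and 86% for the questions in their order, and says the plateau of left-handed product “hints at slow onward loss or racemisation”. Its excess at 2.5 h stands below my 55.6%.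

The flask gives 61.1%, 1.37% and 90.9%, in the same order.

    reagent + left-handed substrate → left-handed product (k = 0.706 M⁻¹ h⁻¹)
    reagent + right-handed substrate → right-handed product (k = 0.0324 M⁻¹ h⁻¹)
    left-handed substrate ⇌ achiral form (K = 0.0890, k = 0.463 h⁻¹)
    right-handed substrate ⇌ achiral form (K = 0.0890, k = 0.463 h⁻¹)
    achiral form → waste (k = 0.0532 h⁻¹)
    left-handed product ⇌ right-handed product (k = 0.157 h⁻¹)
    reagent → decomposition product (k = 4.59 × 10⁻⁵ h⁻¹)
    achiral form → side product (k = 0.00689 h⁻¹)

By 50 h the flask has sent a net 37.9% of the charge from left-handed product to right-handed product, against 42.4% of right-handed product standing there. Carrying 61.1% at τ from 2.5 h to 50 h gives 0.0250% against the flask's 1.37%, and carrying 62.4% the same way in the neighbour with 0.050 M of reagent gives 0.0255% against its 2.47%, with 26.2% of left-handed substrate still present.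

The runs were computed for an exercise; the scatter is artificial.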